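**Retrosynthetic overview**

- The strategy rests on ring A (C4a, C5, C6, C7, C8, C8a of the chromone): a fully substituted benzene carrying OH (C5), CH3 (C6), OH (C7), CH3 (C8) and the ring oxygen (C8a), fused to the pyranone along C4a–C8a.
- The last disconnection is the O–Si bond at C7. Before that, ring A is cut into a pyranonyl diazo ethyl ketone and 1-(triisopropylsilyloxy)propyne by a photochemical benzannulation (bonds C8–C8a, C5–C6, C7–C8, C4a–C5).
- The diazo ketone comes from 6-heptadecyl-4-oxo-4H-pyran-2-carboxylic acid (acid chloride plus diazoethane). The acid comes from a 2,4,6-triketo ester assembled from acetylacetone, 1-bromohexadecane and diethyl oxalate.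
- The siloxyalkyne comes from ethyl acetate by ynolate chemistry.
- Ring order: pyranone ring first (step 3), benzene ring A second (step 6).

Key step: step 6

Assumption: the target has no stereocenter; diazoethane is used as a freshly prepared, KOH-dried ether solution, and 365 nm light is taken to excite the diazo ketone while the pyranone absorbs little at that wavelength.

**Route**

Step 1
Reactants: 1 acetylacetone; 2 1-bromohexadecane
Product: 4 henicosane-2,4-dione, via acetylacetone dianion 3 (not isolated)
Conditions: LiN(iPr)2 (2.1 equiv), THF, 0 °C; then 2, 0 °C to rt; aq HCl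
Reagents that add atoms: none
Why: Two equivalents of LiN(iPr)2 give the acetylacetone dianion, whose terminal carbanion is the most nucleophilic site and is alkylated by the primary bromide (Hauser-type β-diketone dianion alkylation), the chelated enolate staying untouched.

Step 2
Reactants: 4 henicosane-2,4-dione; 5 diethyl oxalate
Product: 7 ethyl 2,4,6-trioxotricosanoate, via diketone dianion 6 (not isolated)
Conditions: LiN(iPr)2 (2.2 equiv), THF, −78 to 0 °C; cannulate into (CO2Et)2 (3 equiv), THF, −78 °C; aq HCl
Reagents that add atoms: none
Why: The second deprotonation of 4 should occur at the C1 methyl group in preference to the C5 methylene, and this terminal carbanion is acylated by one ester group of diethyl oxalate (Claisen-type acylation of a β-diketone dianion), inverse addition to excess oxalate suppressing double addition.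

Step 3
Reactants: 7 ethyl 2,4,6-trioxotricosanoate
Product: 9 6-heptadecyl-4-oxo-4H-pyran-2-carboxylic acid, via pyranone ethyl ester 8 (not isolated)
Conditions: conc. HCl, AcOH, reflux
Reagents that add atoms: water, O
Why: Acid-catalysed cyclodehydration of the 1,3,5-tricarbonyl unit (enol oxygen at C6 onto the C2 ketone) closes the 4-pyranone as in the chelidonic acid synthesis, and the same hot aqueous acid hydrolyses the ester, avoiding hydroxide, which would open the pyranone ring.

Step 4
Reactants: 9 6-heptadecyl-4-oxo-4H-pyran-2-carboxylic acid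
Product: 11 2-(2-diazopropanoyl)-6-heptadecyl-4H-pyran-4-one, via acid chloride 10 (not isolated)
Conditions: (COCl)2, cat. DMF, CH2Cl2, 0 °C to rt; evaporate; CH3CHN2 (3 equiv), Et2O, −20 to 0 °C
Reagents that add atoms: diazoethane, CC=[N+]=[N-]
Why: Vilsmeier-type activation gives acid chloride 10, which acylates diazoethane at carbon (first stage of the Arndt–Eistert sequence) while excess diazoethane consumes the HCl, and 10 has no alpha hydrogen, so it cannot form a ketene.

Step 5
Reactants: 12 ethyl acetate
Product: 14 triisopropyl(prop-1-yn-1-yloxy)silane, via lithium propynolate 13 (not isolated)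
Conditions: CH2Br2, lithium 2,2,6,6-tetramethylpiperidide, THF, −78 °C; LiN(SiMe3)2; n-BuLi, −78 °C to rt; iPr3SiCl, −78 °C to rt
Reagents that add atoms: dibromomethane, BrCBr; triisopropylsilyl chloride, CC(C)[Si](Cl)(C(C)C)C(C)C
Why: Kowalski ynolate chemistry, in which dibromomethyllithium adds to the ester, the derived dibromoketone enolate undergoes bromine–lithium exchange and carbenoid 1,2-shift to ynolate 13, and the bulky silyl chloride traps it on oxygen.

Step 6
Reactants: 11 2-(2-diazopropanoyl)-6-heptadecyl-4H-pyran-4-one; 14 triisopropyl(prop-1-yn-1-yloxy)silane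
Product: 18 2-heptadecyl-5-hydroxy-6,8-dimethyl-7-(triisopropylsilyloxy)-4H-chromen-4-one, via methyl pyranonyl ketene 15 (not isolated), via siloxycyclobutenone 16 (not isolated), via dienylketene 17 (not isolated)
Conditions: hν (365 nm LED), 14 (2 equiv), degassed ClCH2CH2Cl, rt; then 80 °C
Reagents that add atoms: none
Why: Proposed new method: 365 nm light excites the diazo ketone, N2 leaves and the pyranonyl group shifts from the carbonyl carbon to the carbene carbon (Wolff rearrangement, bond C8–C8a) to give ketene 15, whose carbonyl carbon joins the nucleophilic methyl-bearing carbon of 14 and whose alpha carbon joins the silyloxy-bearing carbon in a [2+2] cycloaddition (bonds C5–C6 and C7–C8) to give cyclobutenone 16. Heat or light should open 16 in a reversible conrotatory four-electron process to dienylketene 17, and ring A then closes as a six-membered carbocycle by disrotatory six-electron electrocyclization of the ketene carbon onto pyranone C3 (bond C4a–C5), after which the cyclohexadienone tautomerizes to the C5 phenol. The closest known reaction type is the Danheiser benzannulation of vinyl, aryl and heteroaryl diazomethyl ketones with siloxyalkynes; new here are the cross-conjugated pyranone C2=C3 bond as the ene partner and the methyl group on the diazo carbon. No stereocenter remains in the product, and the one in 16 is lost on ring opening. The regiochemistry of the cycloaddition is set by the polarization of the siloxyalkyne, closure can only reach C3 because the other neighbour of the ketene-bearing carbon is the ring oxygen, and because the opening of 16 is reversible both alkene geometries of 17 can drain through the E isomer that cyclizes. The main competing process, a 1,2-hydrogen shift of the carbene to a vinyl ketone, should be limited by direct irradiation without a metal catalyst.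

Step 7
Reactants: 18 2-heptadecyl-5-hydroxy-6,8-dimethyl-7-(triisopropylsilyloxy)-4H-chromen-4-one
Product: 19 2-heptadecyl-5,7-dihydroxy-6,8-dimethyl-4H-chromen-4-one (CNP0129113.0)
Conditions: Bu4NF (1.1 equiv), THF, 0 °C; aq NH4Cl
Reagents that add atoms: none
Why: Fluoride-induced cleavage of the aryl silyl ether, driven by formation of the strong Si–F bond, frees the C7 phenol under conditions that leave the chromone and the hydrogen-bonded C5 phenol untouched.

**Compound list**

1 | acetylacetone (pentane-2,4-dione) | CC(=O)CC(C)=O | starting material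
2 | 1-bromohexadecane | CCCCCCCCCCCCCCCCBr | starting material
3 | dilithium dianion of acetylacetone (1,3-bis-enolate) | [Li+].[Li+].C=C([O-])C=C(C)[O-] | intermediate
4 | henicosane-2,4-dione | CCCCCCCCCCCCCCCCCC(=O)CC(C)=O | intermediate
5 | diethyl oxalate | CCOC(=O)C(=O)OCC | starting material
6 | dilithium dianion of henicosane-2,4-dione (1,3-bis-enolate, terminal CH2) | [Li+].[Li+].C=C([O-])C=C([O-])CCCCCCCCCCCCCCCCC | intermediate
7 | ethyl 2,4,6-trioxotricosanoate | CCCCCCCCCCCCCCCCCC(=O)CC(=O)CC(=O)C(=O)OCC | intermediate
8 | ethyl 6-heptadecyl-4-oxo-4H-pyran-2-carboxylate | CCCCCCCCCCCCCCCCCc1cc(=O)cc(C(=O)OCC)o1 | intermediate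
9 | 6-heptadecyl-4-oxo-4H-pyran-2-carboxylic acid | CCCCCCCCCCCCCCCCCc1cc(=O)cc(C(=O)O)o1 | intermediate
10 | 6-heptadecyl-4-oxo-4H-pyran-2-carbonyl chloride | CCCCCCCCCCCCCCCCCc1cc(=O)cc(C(=O)Cl)o1 | intermediate
11 | 2-(2-diazopropanoyl)-6-heptadecyl-4H-pyran-4-one | CCCCCCCCCCCCCCCCCc1cc(=O)cc(C(=O)C(C)=[N+]=[N-])o1 | intermediate
12 | ethyl acetate | CCOC(C)=O | starting material
13 | lithium prop-1-yn-1-olate | [Li+].CC#C[O-] | intermediate
14 | triisopropyl(prop-1-yn-1-yloxy)silane | CC#CO[Si](C(C)C)(C(C)C)C(C)C | intermediate
15 | 6-heptadecyl-2-(1-oxoprop-1-en-2-yl)-4H-pyran-4-one (methyl pyranonyl ketene) | CCCCCCCCCCCCCCCCCc1cc(=O)cc(C(C)=C=O)o1 | intermediate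
16 | 2-[1,3-dimethyl-4-oxo-2-(triisopropylsilyloxy)cyclobut-2-en-1-yl]-6-heptadecyl-4H-pyran-4-one (racemic) | CCCCCCCCCCCCCCCCCc1cc(=O)cc(C2(C)C(=O)C(C)=C2O[Si](C(C)C)(C(C)C)C(C)C)o1 | intermediate
17 | 6-heptadecyl-2-[(2E)-4-methyl-5-oxo-3-(triisopropylsilyloxy)penta-2,4-dien-2-yl]-4H-pyran-4-one | CCCCCCCCCCCCCCCCCc1cc(=O)cc(/C(C)=C(/O[Si](C(C)C)(C(C)C)C(C)C)C(C)=C=O)o1 | intermediate
18 | 2-heptadecyl-5-hydroxy-6,8-dimethyl-7-(triisopropylsilyloxy)-4H-chromen-4-one | CCCCCCCCCCCCCCCCCc1cc(=O)c2c(O)c(C)c(O[Si](C(C)C)(C(C)C)C(C)C)c(C)c2o1 | intermediate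
19 | 2-heptadecyl-5,7-dihydroxy-6,8-dimethyl-4H-chromen-4-one | CCCCCCCCCCCCCCCCCc1cc(=O)c2c(O)c(C)c(O)c(C)c2o1 | target

**Step count**

Total steps: 7. Longest linear sequence: 6 steps (steps 1, 2, 3, 4, 6, 7); step 5 is a one-step side branch that joins at step 6.

**Steps most likely to fail**

Step 6 (benzannulation). What may go wrong: the photogenerated carbene undergoes 1,2-hydrogen shift from the methyl group instead of the Wolff shift, the pyranone ring undergoes its own photorearrangement, or the six-electron closure onto pyranone C3 is too slow and the ketene is lost to dimerization. The fallback uses known chemistry only and gives up the benzannulation. It sets out from 1-bromohexadecane 2 and comes back to the route at target 19. The dianion of ethyl acetoacetate (NaH, then n-BuLi, THF, 0 °C) is alkylated with 2 to give ethyl 3-oxoicosanoate F1 by Huckin–Weiler alkylation. F1 is then heated with commercial 2,4-dimethylbenzene-1,3,5-triol (Oc1cc(O)c(C)c(O)c1C), neat or in diphenyl ether at about 240 °C (Mentzer chromone synthesis, the oxygen counterpart of the Conrad–Limpach cyclization). The only free ring carbon of the triol is acylated and a flanking phenol condenses with the ketone; by the symmetry of the triol only one chromone can result, which is 19. Uncatalysed thermal conditions are chosen because acid would favour the Pechmann coumarin.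

Step 4 (diazo ketone). What may go wrong: dipolar cycloaddition of diazoethane to the electron-poor pyranone double bonds, chlorination at the C4 carbonyl by oxalyl chloride, or conversion of the diazo ketone to the alpha-chloro ketone by HCl. The fallback sets out from acid chloride 10, made from acid 9 as before, and comes back to the route at diazo ketone 11. Negishi acylation of EtZnBr with 10 (cat. Pd(PPh3)4, zerovalent palladium, THF, 0 °C) should give 6-heptadecyl-2-propanoyl-4H-pyran-4-one F2 as the ethyl ketone. F2 is then converted into its lithium enolate (LiN(SiMe3)2, THF, −78 °C) and trifluoroacetylated with CF3CO2CH2CF3 to give 6-heptadecyl-2-(4,4,4-trifluoro-2-methyl-3-oxobutanoyl)-4H-pyran-4-one F3 as the activated diketone. F3 is then treated with MsN3, Et3N and water in MeCN, which should effect detrifluoroacetylative diazo transfer to 11, so no diazoalkane is handled.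

Step 5 (siloxyalkyne). What may go wrong: enolization of ethyl acetate by dibromomethyllithium instead of addition, silylation of the ynolate on carbon, or loss of the hydrolytically sensitive product during isolation. The fallback replaces the silyl ynol ether by commercial 1-ethoxyprop-1-yne. It sets out from diazo ketone 11 and comes back to the route at target 19. Irradiation of 11 with the ethoxyalkyne under the irradiation conditions of the key step should give, by way of ketene 15, 2-(2-ethoxy-1,3-dimethyl-4-oxocyclobut-2-en-1-yl)-6-heptadecyl-4H-pyran-4-one F4 as the cycloadduct. F4 should then open on warming to 2-[(2E)-3-ethoxy-4-methyl-5-oxopenta-2,4-dien-2-yl]-6-heptadecyl-4H-pyran-4-one F5 as the dienylketene. F5 should then close onto pyranone C3 and tautomerize to 7-ethoxy-2-heptadecyl-5-hydroxy-6,8-dimethyl-4H-chromen-4-one F6 as the ethyl ether of the target. F6 is then treated with BBr3 (CH2Cl2, −78 °C to rt), which cleaves the ethyl ether to give 19.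

**Further compounds**

F1 | step 6 | ethyl 3-oxoicosanoate | CCCCCCCCCCCCCCCCCC(=O)CC(=O)OCC
F2 | step 4 | 6-heptadecyl-2-propanoyl-4H-pyran-4-one | CCCCCCCCCCCCCCCCCc1cc(=O)cc(C(=O)CC)o1
F3 | step 4 | 6-heptadecyl-2-(4,4,4-trifluoro-2-methyl-3-oxobutanoyl)-4H-pyran-4-one | CCCCCCCCCCCCCCCCCc1cc(=O)cc(C(=O)C(C)C(=O)C(F)(F)F)o1
F4 | step 5 | 2-(2-ethoxy-1,3-dimethyl-4-oxocyclobut-2-en-1-yl)-6-heptadecyl-4H-pyran-4-one | CCCCCCCCCCCCCCCCCc1cc(=O)cc(C2(C)C(=O)C(C)=C2OCC)o1
F5 | step 5 | 2-[(2E)-3-ethoxy-4-methyl-5-oxopenta-2,4-dien-2-yl]-6-heptadecyl-4H-pyran-4-one | CCCCCCCCCCCCCCCCCc1cc(=O)cc(/C(C)=C(/OCC)C(C)=C=O)o1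
F6 | step 5 | 7-ethoxy-2-heptadecyl-5-hydroxy-6,8-dimethyl-4H-chromen-4-one | CCCCCCCCCCCCCCCCCc1cc(=O)c2c(O)c(C)c(OCC)c(C)c2o1
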